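**Strategy.** Everything rests on cutting the pyran (ring B) off the C5=C6 vinylogous ester of ring A (C1 = diprenyl carbon). The C6 oxygen belongs to a cyclic trione, the carbon on C5 is formaldehyde, and the CH2–CMe2 pair is 2-methylpropene. One operation, Knoevenagel condensation at C5 followed by an oxa-Diels–Alder addition, makes the C5–CH2, CH2–CH2 and O–CMe2 bonds and closes ring B as a dihydropyran. DDQ then introduces the ring-B alkene. The precursor is enolised 2-benzoyl-4,4-diprenylcyclohexane-1,3,5-trione, whose C5 is the only free ring carbon; it is made in two steps from dimethyl malonate, prenyl bromide and benzoylacetone.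

Key step: step 3

Remark: the target is achiral, β-triketones are drawn as one enol tautomer, and enolates formed by deprotonation are treated as ionised forms of the numbered compounds, not as separate compounds.

Step 1
Reactants: 1 dimethyl malonate; 2 1-bromo-3-methylbut-2-ene (prenyl bromide, 2.2 equiv)
Product: 4 dimethyl 2,2-bis(3-methylbut-2-enyl)malonate, via monoprenylated malonate 3 (not isolated)
Conditions: NaH (2.3 equiv), THF/DMF, 0 °C → rt
Reagents that add atoms: none
Why: Twofold SN2 C-alkylation of the malonate enolate (malonic ester alkylation) by the primary allylic bromide at its CH2 terminus should install the quaternary carbon that becomes C1 of ring A.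

Step 2
Reactants: 4 dimethyl 2,2-bis(3-methylbut-2-enyl)malonate; 5 1-phenylbutane-1,3-dione (benzoylacetone)
Product: 7 2-benzoyl-4,4-bis(3-methylbut-2-enyl)cyclohexane-1,3,5-trione (enol form), via triketo ester 6 (not isolated)
Conditions: 5, LiN(iPr)2 (3.2 equiv), THF, −78 → 0 °C; add 4, 0 → 65 °C; then 1 M HCl
Reagents that add atoms: none
Why: The dilithio dianion of 5 should be acylated at its terminal CH2 by one ester group of 4 (γ-acylation of a β-diketone dianion by an ester without α-hydrogen), and the dienolate of 6 should then close by an intramolecular Claisen (Dieckmann-type) condensation of the CH2 between the benzoyl group and the neighbouring ketone onto the second ester, helped by the gem-dialkyl effect, with aldol aromatisation blocked by the quaternary carbon and the doubly enolised trione as thermodynamic sink.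

Step 3
Reactants: 7 2-benzoyl-4,4-bis(3-methylbut-2-enyl)cyclohexane-1,3,5-trione; 8 formaldehyde (charged as paraformaldehyde, 3 equiv); 9 2-methylpropene (about 20 equiv, condensed)
Product: 11 6-benzoyl-7-hydroxy-2,2-dimethyl-8,8-bis(3-methylbut-2-enyl)-3,4-dihydro-2H-chromen-5(8H)-one, via 5-methylene trione 10 (not isolated)
Conditions: (CH2O)n, 2-methylpropene (excess), ethylenediammonium diacetate (10 mol%), 1,4-dioxane, sealed tube, 90 °C
Reagents that add atoms: none
Why: Ethylenediammonium diacetate should mediate Knoevenagel condensation of formaldehyde at C5, the only unsubstituted nucleophilic carbon of ring A, to give with loss of water the 5-methylene trione 10, whose O=C6–C5=CH2 unit is an electron-poor 1-oxadiene held s-cis by the ring. This heterodiene should add 2-methylpropene in an inverse-electron-demand hetero-Diels–Alder reaction through an asynchronous transition state in which the CH2–CH2 bond leads and the oxygen closes onto the carbon carrying the developing tertiary cation, which fixes the O–CMe2 orientation. The closest known reaction type is the domino Knoevenagel/hetero-Diels–Alder reaction of cyclic 1,3-diones and dearomatised phloroglucinol triketones with aldehydes and alkenes, including three-component pyran annulations of 2-hydroxy-1,4-naphthoquinone and 4-hydroxycoumarin with formaldehyde and simple alkenes. Ring B closes by an intermolecular [4+2] cycloaddition (O, C6, C5 and the new CH2 plus the two alkene carbons), and no stereocentre arises because the two new sp3 centres are CH2 and CMe2. Three selectivities are needed: the alkene rather than a second molecule of 7 must capture 10, which the large excess of condensed alkene and heating should secure, since the Michael dimer reverts to 10 under these conditions; the C6 rather than the C4 oxygen must close, which is favoured because C6=O is an isolated ketone next to the quaternary C1 whereas the C4 oxygen is tied into the hydrogen-bonded enol chelate of the benzoyl triketone; and 2-methylpropene must win over the prenyl alkenes, which cannot reach the diene intramolecularly without a bridgehead alkene and are outnumbered intermolecularly.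

Step 4
Reactants: 11 6-benzoyl-7-hydroxy-2,2-dimethyl-8,8-bis(3-methylbut-2-enyl)-3,4-dihydro-2H-chromen-5(8H)-one
Product: 12 6-benzoyl-7-hydroxy-2,2-dimethyl-8,8-bis(3-methylbut-2-enyl)-2H-chromen-5(8H)-one (CNP0138894.0)
Conditions: DDQ (1.5 equiv), 1,4-dioxane, 100 °C
Reagents that add atoms: none
Why: 2,3-Dichloro-5,6-dicyano-1,4-benzoquinone should abstract hydride from the ring-B CH2 attached to C5 (C4 of the chromenone), the cation being stabilised as an oxocarbenium ion through the C5=C6 enol ether, and loss of the neighbouring C3 proton should give the 2H-pyran, as in the DDQ dehydrogenation known for chromans and for dihydropyrans fused to quinones, pyranones and quinolinones, while the quaternary C1 rules out aromatisation of ring A.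

**Compound list**

1 | dimethyl malonate | COC(=O)CC(=O)OC | starting material
2 | 1-bromo-3-methylbut-2-ene (prenyl bromide) | CC(C)=CCBr | starting material
3 | dimethyl 2-(3-methylbut-2-enyl)malonate | COC(=O)C(CC=C(C)C)C(=O)OC | intermediate
4 | dimethyl 2,2-bis(3-methylbut-2-enyl)malonate | COC(=O)C(CC=C(C)C)(CC=C(C)C)C(=O)OC | intermediate
5 | 1-phenylbutane-1,3-dione (benzoylacetone) | CC(=O)CC(=O)c1ccccc1 | starting material
6 | methyl 2,2-bis(3-methylbut-2-enyl)-3,5,7-trioxo-7-phenylheptanoate | COC(=O)C(CC=C(C)C)(CC=C(C)C)C(=O)CC(=O)CC(=O)c1ccccc1 | intermediate
7 | 2-benzoyl-4,4-bis(3-methylbut-2-enyl)cyclohexane-1,3,5-trione, enol form (ring A: C1 diprenyl, C2 enol OH, C3 benzoyl, C4 C=O, C5 H, C6 enol OH) | CC(C)=CCC1(CC=C(C)C)C(O)=C(C(=O)c2ccccc2)C(=O)C=C1O | intermediate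
8 | formaldehyde | C=O | starting material
9 | 2-methylpropene | CC(C)=C | starting material
10 | 2-benzoyl-6-methylidene-4,4-bis(3-methylbut-2-enyl)cyclohexane-1,3,5-trione, enol form (5-methylene trione) | CC(C)=CCC1(CC=C(C)C)C(O)=C(C(=O)c2ccccc2)C(=O)C(=C)C1=O | intermediate
11 | 6-benzoyl-7-hydroxy-2,2-dimethyl-8,8-bis(3-methylbut-2-enyl)-3,4-dihydro-2H-chromen-5(8H)-one | CC(C)=CCC1(CC=C(C)C)C(O)=C(C(=O)c2ccccc2)C(=O)C2=C1OC(C)(C)CC2 | intermediate
12 | 6-benzoyl-7-hydroxy-2,2-dimethyl-8,8-bis(3-methylbut-2-enyl)-2H-chromen-5(8H)-one (CNP0138894.0, achiral) | CC(C)=CCC1(CC=C(C)C)C(O)=C(C(=O)c2ccccc2)C(=O)C2=C1OC(C)(C)C=C2 | target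

**Count.** Total steps: 4. Longest linear sequence: 4 steps (1 → 4 → 7 → 11 → 12).

**Steps most likely to fail**

Step 3. The transient methylene trione 10 may be captured by a second molecule of 7 (Michael addition to a methylene-bridged dimer) or by a prenyl alkene faster than by the gaseous alkene, and the cycloaddition may close through the C4 oxygen. The fallback generates the heterodiene separately and sets out from 7. A Mannich reaction with aqueous CH2O and Me2NH in EtOH at 20 °C should give the Mannich base 2-benzoyl-6-[(dimethylamino)methyl]-4,4-bis(3-methylbut-2-enyl)cyclohexane-1,3,5-trione F1, which is freed from unreacted 7. Heating F1 with excess 9 in toluene in a sealed tube at 110 °C should release 10 slowly by thermal loss of dimethylamine, in the absence of free 7. The [4+2] addition then comes back to the route at 11. Mannich bases of acidic enols are established thermal precursors of such heterodienes.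

Step 2. Attack of the dianion on the hindered, doubly α-substituted ester may be slow, so that proton exchange and retro-Claisen cleavage of the quaternary β-keto ester compete, or the sequence stalls at the open-chain stage. The fallback changes from the anionic ester condensation to Lewis-acid acylation of a silyl dienol ether and sets out from 4 and 5. Saponification of 4 (KOH, aqueous EtOH, reflux, then cold dilute HCl) should give 2,2-bis(3-methylbut-2-enyl)malonic acid F2, which (COCl)2 with catalytic DMF in CH2Cl2 at 0 °C → rt should convert into 2,2-bis(3-methylbut-2-enyl)malonyl dichloride F3. In parallel, 5 with Me3SiCl and Et3N should give 4-phenyl-4-(trimethylsilyloxy)but-3-en-2-one F4 (the regioisomeric silyl enol ether would lead on to the same diene). LiN(iPr)2 followed by Me3SiCl in THF at −78 °C should then give 1-phenyl-1,3-bis(trimethylsilyloxy)buta-1,3-diene F5. F3 and F5 with catalytic Me3SiOSO2CF3 in CH2Cl2 at −78 → 20 °C, then aqueous work-up, should undergo a formal [3+3] cyclisation by C-acylation at the terminal and then at the central carbon of the diene. This comes back to the route at 7.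

Step 4. Hydride abstraction from the ring-B CH2 may be slowed by the electron-poor triketone, so that oxidation at the allylic CH2 groups of the prenyl chains or thermal ring opening and re-closure of the 2H-pyran at the other oxygen intervenes. The fallback brings in the alkene at the aldehyde oxidation level instead of by dehydrogenation and sets out from 7. Condensation with 3-methylbut-2-enal (CC(C)=CC=O) and catalytic ethylenediammonium diacetate in toluene at 80 °C should give the Knoevenagel dienone 2-benzoyl-6-(3-methylbut-2-enylidene)-4,4-bis(3-methylbut-2-enyl)cyclohexane-1,3,5-trione F6 (not isolated, alkene geometry mobile). This should close by reversible oxa-6π electrocyclisation through the C6 oxygen, the known formal [3+3] pyran annulation of 1,3-dicarbonyls with enals. It comes back to the route at 12 and bypasses steps 3 and 4.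

Further compounds
F1 | step 3 | 2-benzoyl-6-[(dimethylamino)methyl]-4,4-bis(3-methylbut-2-enyl)cyclohexane-1,3,5-trione (enol form) | CC(C)=CCC1(CC=C(C)C)C(O)=C(C(=O)c2ccccc2)C(=O)C(CN(C)C)=C1O
F2 | step 2 | 2,2-bis(3-methylbut-2-enyl)malonic acid | OC(=O)C(CC=C(C)C)(CC=C(C)C)C(=O)O
F3 | step 2 | 2,2-bis(3-methylbut-2-enyl)malonyl dichloride | ClC(=O)C(CC=C(C)C)(CC=C(C)C)C(Cl)=O
F4 | step 2 | 4-phenyl-4-(trimethylsilyloxy)but-3-en-2-one (alkene geometry of no consequence) | CC(=O)C=C(O[Si](C)(C)C)c1ccccc1
F5 | step 2 | 1-phenyl-1,3-bis(trimethylsilyloxy)buta-1,3-diene (alkene geometry of no consequence) | C=C(O[Si](C)(C)C)C=C(O[Si](C)(C)C)c1ccccc1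
F6 | step 4 | 2-benzoyl-6-(3-methylbut-2-enylidene)-4,4-bis(3-methylbut-2-enyl)cyclohexane-1,3,5-trione (enol form, not isolated) | CC(C)=CCC1(CC=C(C)C)C(O)=C(C(=O)c2ccccc2)C(=O)C(=CC=C(C)C)C1=O
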